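**Retrosynthetic overview**

1. Target 25 ⇐ thermal Cope ring contraction of the ten-membered (E,E)-1(10),4-diene of germacranolide 24: C5–C10 forms and C2–C3 breaks. The enabling feature is the 1,5-diene C2=C1–C10–C5–C4=C3, i.e. the vinyl group on quaternary ring carbon C10 beside the acrolein methylene on ring carbon C5 of the cyclohexane.
2. 24 ⇐ 6-epi alcohol 20 by Mitsunobu inversion with angelic acid, desilylation and oxidation of C15.
3. Ten-membered carbocycle and α-methylene lactone of 20 ⇐ CrCl2-mediated intramolecular allylation (C6–C7) of the bromomethyl-butenolide enal 18.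
4. 18 ⇐ enantioselective vinylogous Mukaiyama aldol (C8–C9) of enal 7 with silyloxyfuran 13 (from furan-3-ylmethanol), then carbonylative formylation (C6).
5. 7 ⇐ anti-carbomagnesiation/iodination of propargyl alcohol and cross-metathesis with methacrolein. Ring order: butenolide, then ten-membered ring, then cyclohexane (last).

Key step: step 16

Remark: atoms carry germacrane/elemane numbering (C1–C10 are the carbons of the ten-membered ring, C11–C13 the lactone carbons, C14 the methyl on C10, C15 the formyl carbon on C4); the target is (5R,6S,7S,8R,9S,10S).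
Assumption: the sense of induction of the bisphosphoramide in step 7 is taken by analogy with simpler silyloxyfurans; the antipodal catalyst would be used if the opposite sense were met.

**Step 1**
Reactants: 1 but-3-en-1-ylmagnesium bromide; 2 prop-2-yn-1-ol
Product: 4 (2Z)-2-(but-3-en-1-yl)-3-iodoprop-2-en-1-ol, via alkenylmagnesium alkoxide chelate 3 (not isolated)
Conditions: 1 (2.5 equiv), CuI (10 mol%), THF, −10 °C → rt; then I2, −40 °C → rt; aq. NH4Cl
Reagents that add atoms: iodine, II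
Why: Copper-catalysed anti-carbomagnesiation of the magnesium alkoxide of propargyl alcohol should place the butenyl group on the internal carbon and magnesium on the terminal carbon in a five-membered chelate, and iodinolysis with retention gives the Z-iodoalkene (only double-bond geometry is set).

**Step 2**
Reactants: 4 (2Z)-2-(but-3-en-1-yl)-3-iodoprop-2-en-1-ol
Product: 5 tert-butyl{[(2Z)-2-(but-3-en-1-yl)-3-iodoprop-2-en-1-yl]oxy}diphenylsilane
Conditions: TBDPSCl, imidazole, DMF, rt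
Reagents that add atoms: tert-butyl(chloro)diphenylsilane, CC(C)(C)[Si](Cl)(c1ccccc1)c1ccccc1
Why: Standard silylation of a primary allylic alcohol gives an ether that should survive every step up to step 14.

**Step 3**
Reactants: 5 tert-butyl{[(2Z)-2-(but-3-en-1-yl)-3-iodoprop-2-en-1-yl]oxy}diphenylsilane; 6 2-methylprop-2-enal (methacrolein)
Product: 7 (2E,6Z)-6-{[(tert-butyldiphenylsilyl)oxy]methyl}-7-iodo-2-methylhepta-2,6-dienal
Conditions: second-generation Grubbs catalyst RuCl2(=CHPh)(PCy3)(1,3-dimesitylimidazolidin-2-ylidene) (5 mol%), 6 (5 equiv), CH2Cl2, 40 °C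
Reagents that add atoms: none
Why: Olefin cross-metathesis of the monosubstituted alkene with methacrolein should give the thermodynamically preferred E-enal (C10=C1), the trisubstituted iodoalkene being inert to the ruthenium carbene.

**Step 4**
Reactants: 8 furan-3-ylmethanol
Product: 9 3-{[(4-methoxybenzyl)oxy]methyl}furan
Conditions: NaH, PMBCl, Bu4NI (cat.), THF, 0 °C → rt
Reagents that add atoms: 4-methoxybenzyl chloride, COc1ccc(CCl)cc1
Why: Williamson etherification of the primary alkoxide installs the ether that later directs lithiation and masks the C13 oxygen.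

**Step 5**
Reactants: 9 3-{[(4-methoxybenzyl)oxy]methyl}furan
Product: 12 3-{[(4-methoxybenzyl)oxy]methyl}furan-2(5H)-one, via 2-lithiofuran 10 (not isolated), via furan-2-ylboronate 11 (not isolated)
Conditions: n-BuLi, THF, −78 → 0 °C; B(OMe)3, −78 °C → rt; H2O2 (30%, 1.2 equiv), AcOH, 0 °C; Et3N (cat.)
Reagents that add atoms: hydrogen peroxide, OO
Why: Ether-directed lithiation at C2 of the furan, borylation and peroxide oxidation should give the 2-hydroxyfuran, which tautomerises to the conjugated α-substituted butenolide (an oxidative dearomatisation of the furan).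

**Step 6**
Reactants: 12 3-{[(4-methoxybenzyl)oxy]methyl}furan-2(5H)-one
Product: 13 tert-butyl[(3-{[(4-methoxybenzyl)oxy]methyl}furan-2-yl)oxy]dimethylsilane
Conditions: TBSOTf, Et3N, CH2Cl2, 0 °C
Reagents that add atoms: tert-butyldimethylsilyl trifluoromethanesulfonate, CC(C)(C)[Si](C)(C)OS(=O)(=O)C(F)(F)F
Why: Soft enolisation and O-silylation of the butenolide give the 2-silyloxyfuran, the dienolate equivalent needed for the vinylogous aldol addition.

**Step 7**
Reactants: 7 (2E,6Z)-6-{[(tert-butyldiphenylsilyl)oxy]methyl}-7-iodo-2-methylhepta-2,6-dienal; 13 tert-butyl[(3-{[(4-methoxybenzyl)oxy]methyl}furan-2-yl)oxy]dimethylsilane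
Product: 14 (5R)-5-[(1S,2E,6Z)-6-{[(tert-butyldiphenylsilyl)oxy]methyl}-1-hydroxy-7-iodo-2-methylhepta-2,6-dien-1-yl]-3-{[(4-methoxybenzyl)oxy]methyl}furan-2(5H)-one
Conditions: SiCl4 (1.1 equiv), (R,R)-N,N'-dimethyl-1,1'-binaphthyl-2,2'-diamine-derived bisphosphoramide (5 mol%), i-Pr2NEt (10 mol%), CH2Cl2, −78 °C; aq. NaHCO3
Reagents that add atoms: none
Why: In this catalytic enantioselective vinylogous Mukaiyama aldol addition the silyloxyfuran should attack through its C5 on the Re face of the enal bound to the chiral Lewis base–trichlorosilyl cation, the open transition state giving the anti (erythro) adduct and thereby setting C8 (R) and C9 (S) together.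

**Step 8**
Reactants: 14 (5R)-5-[(1S,2E,6Z)-6-{[(tert-butyldiphenylsilyl)oxy]methyl}-1-hydroxy-7-iodo-2-methylhepta-2,6-dien-1-yl]-3-{[(4-methoxybenzyl)oxy]methyl}furan-2(5H)-one
Product: 15 (2Z,6E,8S)-3-{[(tert-butyldiphenylsilyl)oxy]methyl}-8-hydroxy-8-[(2R)-4-{[(4-methoxybenzyl)oxy]methyl}-5-oxo-2,5-dihydrofuran-2-yl]-7-methylocta-2,6-dienal
Conditions: Pd(PPh3)4 (5 mol%), CO (3 bar), Bu3SnH (slow addition), THF, 50 °C
Reagents that add atoms: carbon monoxide, [C-]#[O+]
Why: Palladium-catalysed reductive carbonylation (formylation) of the alkenyl iodide proceeds with retention of geometry to the Z-enal (C6), and it is run before acetylation so that zerovalent palladium meets no allylic acetate.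

**Step 9**
Reactants: 15 (2Z,6E,8S)-3-{[(tert-butyldiphenylsilyl)oxy]methyl}-8-hydroxy-8-[(2R)-4-{[(4-methoxybenzyl)oxy]methyl}-5-oxo-2,5-dihydrofuran-2-yl]-7-methylocta-2,6-dienal
Product: 16 (1S,2E,6Z)-6-{[(tert-butyldiphenylsilyl)oxy]methyl}-1-[(2R)-4-{[(4-methoxybenzyl)oxy]methyl}-5-oxo-2,5-dihydrofuran-2-yl]-2-methyl-8-oxoocta-2,6-dien-1-yl acetate
Conditions: Ac2O, pyridine, DMAP (cat.), CH2Cl2, 0 °C
Reagents that add atoms: acetic anhydride, CC(=O)OC(C)=O
Why: Acylation of the secondary allylic alcohol installs the C9 acetate of the target early, at a position that is not α to any later aldehyde or metal centre.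

**Step 10**
Reactants: 16 (1S,2E,6Z)-6-{[(tert-butyldiphenylsilyl)oxy]methyl}-1-[(2R)-4-{[(4-methoxybenzyl)oxy]methyl}-5-oxo-2,5-dihydrofuran-2-yl]-2-methyl-8-oxoocta-2,6-dien-1-yl acetate
Product: 17 (1S,2E,6Z)-6-{[(tert-butyldiphenylsilyl)oxy]methyl}-1-[(2R)-4-(hydroxymethyl)-5-oxo-2,5-dihydrofuran-2-yl]-2-methyl-8-oxoocta-2,6-dien-1-yl acetate
Conditions: DDQ, CH2Cl2/pH 7 buffer, 0 °C
Reagents that add atoms: none
Why: Oxidative cleavage of the 4-methoxybenzyl ether under buffered conditions frees the C13 alcohol without touching the silyl ether, the acetate or the enal.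

**Step 11**
Reactants: 17 (1S,2E,6Z)-6-{[(tert-butyldiphenylsilyl)oxy]methyl}-1-[(2R)-4-(hydroxymethyl)-5-oxo-2,5-dihydrofuran-2-yl]-2-methyl-8-oxoocta-2,6-dien-1-yl acetate
Product: 18 (1S,2E,6Z)-1-[(2R)-4-(bromomethyl)-5-oxo-2,5-dihydrofuran-2-yl]-6-{[(tert-butyldiphenylsilyl)oxy]methyl}-2-methyl-8-oxoocta-2,6-dien-1-yl acetate
Conditions: NBS, Me2S, CH2Cl2, −20 → 0 °C
Reagents that add atoms: N-bromosuccinimide, BrN1C(=O)CCC1=O
Why: Corey–Kim-type bromination through the alkoxysulfonium salt converts the allylic primary alcohol into the bromide under neutral conditions that spare the enal and the base-sensitive butenolide.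

**Step 12**
Reactants: 18 (1S,2E,6Z)-1-[(2R)-4-(bromomethyl)-5-oxo-2,5-dihydrofuran-2-yl]-6-{[(tert-butyldiphenylsilyl)oxy]methyl}-2-methyl-8-oxoocta-2,6-dien-1-yl acetate
Product: 20 (1(10)E,4Z,6R,7S,8R,9S)-9-acetoxy-15-[(tert-butyldiphenylsilyl)oxy]-6-hydroxygermacra-1(10),4,11(13)-trien-12,8-olide, via allylchromium species 19 (not isolated)
Conditions: CrCl2 (6 equiv), THF, rt, slow addition of 18 (final 1 mM); aq. NH4Cl
Reagents that add atoms: none
Why: In this intramolecular Nozaki–Hiyama-type allylation the allylchromium species should add through C7 to the enal carbonyl, C7 being attacked anti to the C8 side chain of the butenolide (trans lactone, 7S) and the closed chair transition state with the enal residue equatorial giving the 6,7-anti carbinol (6R), so that the ten-membered ring and the α-methylene lactone form in one operation.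

**Step 13**
Reactants: 20 (1(10)E,4Z,6R,7S,8R,9S)-9-acetoxy-15-[(tert-butyldiphenylsilyl)oxy]-6-hydroxygermacra-1(10),4,11(13)-trien-12,8-olide; 21 (2Z)-2-methylbut-2-enoic acid (angelic acid)
Product: 22 (1(10)E,4Z,6S,7S,8R,9S)-9-acetoxy-15-[(tert-butyldiphenylsilyl)oxy]-6-[(2Z)-2-methylbut-2-enoyloxy]germacra-1(10),4,11(13)-trien-12,8-olide
Conditions: PPh3, DIAD, toluene, 0 °C → rt
Reagents that add atoms: none
Why: Mitsunobu esterification should displace the activated allylic oxyphosphonium group by angelate with SN2 inversion, setting 6S and installing the Z-ester without acylation catalysts that isomerise angelates.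

**Step 14**
Reactants: 22 (1(10)E,4Z,6S,7S,8R,9S)-9-acetoxy-15-[(tert-butyldiphenylsilyl)oxy]-6-[(2Z)-2-methylbut-2-enoyloxy]germacra-1(10),4,11(13)-trien-12,8-olide
Product: 23 (1(10)E,4Z,6S,7S,8R,9S)-9-acetoxy-15-hydroxy-6-[(2Z)-2-methylbut-2-enoyloxy]germacra-1(10),4,11(13)-trien-12,8-olide
Conditions: HF·pyridine, pyridine, THF, 0 °C → rt
Reagents that add atoms: none
Why: Buffered fluoride desilylation frees the C15 alcohol only after O6 is esterified, so that no free 6-hydroxyl can later close onto the cis-disposed C15 aldehyde.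

**Step 15**
Reactants: 23 (1(10)E,4Z,6S,7S,8R,9S)-9-acetoxy-15-hydroxy-6-[(2Z)-2-methylbut-2-enoyloxy]germacra-1(10),4,11(13)-trien-12,8-olide
Product: 24 (1(10)E,4Z,6S,7S,8R,9S)-9-acetoxy-6-[(2Z)-2-methylbut-2-enoyloxy]-15-oxogermacra-1(10),4,11(13)-trien-12,8-olide
Conditions: Dess–Martin periodinane, NaHCO3, CH2Cl2, 0 °C
Reagents that add atoms: none
Why: Dess–Martin oxidation of the primary allylic alcohol under buffered, non-nucleophilic conditions should give the enal without isomerising its ring-constrained geometry.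

**Step 16**
Reactants: 24 (1(10)E,4Z,6S,7S,8R,9S)-9-acetoxy-6-[(2Z)-2-methylbut-2-enoyloxy]-15-oxogermacra-1(10),4,11(13)-trien-12,8-olide
Product: 25 (5R,6S,7S,8R,9S,10S)-9-acetoxy-6-[(2Z)-2-methylbut-2-enoyloxy]-15-oxoelema-1,3,11(13)-trien-12,8-olide (target)
Conditions: toluene (degassed, trace 2,6-di-tert-butyl-4-methylphenol), 110 °C, sealed tube
Reagents that add atoms: none
Why: A concerted suprafacial [3,3]-sigmatropic (Cope) shift of the (E,E)-cyclodeca-1,5-diene forms the C5–C10 bond as C2–C3 breaks, so the cyclohexane closes transannularly by contraction of the ten-membered ring and the C1=C2 vinyl group and the C3=C4 methylene of the acrolein appear at once. The closest known reaction type is the thermal germacranolide-to-elemanolide rearrangement, and the formyl group on C4 (position 2 of the hexa-1,5-diene) should lower the barrier by stabilising the diyl-like transition state. C5 and the quaternary C10 are set together by the chair-like transition state of the E,E-diene, which places C4 and C1 equatorial and H5 and C14 anti on the forming ring. The absolute sense is fixed by the trans-fused butyrolactone at C7–C8, which must stay diequatorial, so that only the conformer leading to (5R,10S) can reach the double-chair geometry. The selectivity needed is chair over boat and one ring conformer over the other, secured by the two E ring double bonds and the trans lactone; relief of medium-ring strain should draw the equilibrium to the elemane.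

**Compound list**

1 | but-3-en-1-ylmagnesium bromide | C=CCC[Mg]Br | starting material
2 | prop-2-yn-1-ol | C#CCO | starting material
3 | 4-(but-3-en-1-yl)-2,5-dihydro-1,2-oxamagnesole (chelated Z-alkenylmagnesium alkoxide) | C=CCCC1=C[Mg]OC1 | intermediate (not isolated)
4 | (2Z)-2-(but-3-en-1-yl)-3-iodoprop-2-en-1-ol | I/C=C(\CO)CCC=C | intermediate
5 | tert-butyl{[(2Z)-2-(but-3-en-1-yl)-3-iodoprop-2-en-1-yl]oxy}diphenylsilane | I/C=C(\CO[Si](c1ccccc1)(c1ccccc1)C(C)(C)C)CCC=C | intermediate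
6 | 2-methylprop-2-enal (methacrolein) | CC(=C)C=O | starting material
7 | (2E,6Z)-6-{[(tert-butyldiphenylsilyl)oxy]methyl}-7-iodo-2-methylhepta-2,6-dienal | I/C=C(\CO[Si](c1ccccc1)(c1ccccc1)C(C)(C)C)CC/C=C(\C)C=O | intermediate
8 | furan-3-ylmethanol | OCc1ccoc1 | starting material
9 | 3-{[(4-methoxybenzyl)oxy]methyl}furan | COc1ccc(COCc2ccoc2)cc1 | intermediate
10 | 2-lithio-3-{[(4-methoxybenzyl)oxy]methyl}furan | COc1ccc(COCc2ccoc2[Li])cc1 | intermediate (not isolated)
11 | dimethyl (3-{[(4-methoxybenzyl)oxy]methyl}furan-2-yl)boronate | COc1ccc(COCc2ccoc2B(OC)OC)cc1 | intermediate (not isolated)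
12 | 3-{[(4-methoxybenzyl)oxy]methyl}furan-2(5H)-one | COc1ccc(COCC2=CCOC2=O)cc1 | intermediate
13 | tert-butyl[(3-{[(4-methoxybenzyl)oxy]methyl}furan-2-yl)oxy]dimethylsilane | COc1ccc(COCc2ccoc2O[Si](C)(C)C(C)(C)C)cc1 | intermediate
14 | (5R)-5-[(1S,2E,6Z)-6-{[(tert-butyldiphenylsilyl)oxy]methyl}-1-hydroxy-7-iodo-2-methylhepta-2,6-dien-1-yl]-3-{[(4-methoxybenzyl)oxy]methyl}furan-2(5H)-one (8R,9S anti aldol adduct) | I/C=C(\CO[Si](c1ccccc1)(c1ccccc1)C(C)(C)C)CC/C=C(\C)[C@H](O)[C@@H]1OC(=O)C(COCc2ccc(OC)cc2)=C1 | intermediate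
15 | (2Z,6E,8S)-3-{[(tert-butyldiphenylsilyl)oxy]methyl}-8-hydroxy-8-[(2R)-4-{[(4-methoxybenzyl)oxy]methyl}-5-oxo-2,5-dihydrofuran-2-yl]-7-methylocta-2,6-dienal | O=C/C=C(\CO[Si](c1ccccc1)(c1ccccc1)C(C)(C)C)CC/C=C(\C)[C@H](O)[C@@H]1OC(=O)C(COCc2ccc(OC)cc2)=C1 | intermediate
16 | (1S,2E,6Z)-6-{[(tert-butyldiphenylsilyl)oxy]methyl}-1-[(2R)-4-{[(4-methoxybenzyl)oxy]methyl}-5-oxo-2,5-dihydrofuran-2-yl]-2-methyl-8-oxoocta-2,6-dien-1-yl acetate | O=C/C=C(\CO[Si](c1ccccc1)(c1ccccc1)C(C)(C)C)CC/C=C(\C)[C@H](OC(C)=O)[C@@H]1OC(=O)C(COCc2ccc(OC)cc2)=C1 | intermediate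
17 | (1S,2E,6Z)-6-{[(tert-butyldiphenylsilyl)oxy]methyl}-1-[(2R)-4-(hydroxymethyl)-5-oxo-2,5-dihydrofuran-2-yl]-2-methyl-8-oxoocta-2,6-dien-1-yl acetate | O=C/C=C(\CO[Si](c1ccccc1)(c1ccccc1)C(C)(C)C)CC/C=C(\C)[C@H](OC(C)=O)[C@@H]1OC(=O)C(CO)=C1 | intermediate
18 | (1S,2E,6Z)-1-[(2R)-4-(bromomethyl)-5-oxo-2,5-dihydrofuran-2-yl]-6-{[(tert-butyldiphenylsilyl)oxy]methyl}-2-methyl-8-oxoocta-2,6-dien-1-yl acetate | O=C/C=C(\CO[Si](c1ccccc1)(c1ccccc1)C(C)(C)C)CC/C=C(\C)[C@H](OC(C)=O)[C@@H]1OC(=O)C(CBr)=C1 | intermediate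
19 | allylchromium dichloride formed from 18 at C13 (trivalent chromium) | O=C/C=C(\CO[Si](c1ccccc1)(c1ccccc1)C(C)(C)C)CC/C=C(\C)[C@H](OC(C)=O)[C@@H]1OC(=O)C(C[Cr](Cl)Cl)=C1 | intermediate (not isolated)
20 | (1(10)E,4Z,6R,7S,8R,9S)-9-acetoxy-15-[(tert-butyldiphenylsilyl)oxy]-6-hydroxygermacra-1(10),4,11(13)-trien-12,8-olide (H6 trans to H7, lactone trans-fused, C15 cis to C6 on the 4,5-double bond) | C1/C(CO[Si](c2ccccc2)(c2ccccc2)C(C)(C)C)=C/[C@@H](O)[C@@H]3C(=C)C(=O)O[C@H]3[C@@H](OC(C)=O)/C(C)=C/C1 | intermediate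
21 | (2Z)-2-methylbut-2-enoic acid (angelic acid) | C/C=C(/C)C(=O)O | starting material
22 | (1(10)E,4Z,6S,7S,8R,9S)-9-acetoxy-15-[(tert-butyldiphenylsilyl)oxy]-6-[(2Z)-2-methylbut-2-enoyloxy]germacra-1(10),4,11(13)-trien-12,8-olide | C1/C(CO[Si](c2ccccc2)(c2ccccc2)C(C)(C)C)=C/[C@H](OC(=O)/C(C)=C\C)[C@@H]3C(=C)C(=O)O[C@H]3[C@@H](OC(C)=O)/C(C)=C/C1 | intermediate
23 | (1(10)E,4Z,6S,7S,8R,9S)-9-acetoxy-15-hydroxy-6-[(2Z)-2-methylbut-2-enoyloxy]germacra-1(10),4,11(13)-trien-12,8-olide | C1/C(CO)=C/[C@H](OC(=O)/C(C)=C\C)[C@@H]3C(=C)C(=O)O[C@H]3[C@@H](OC(C)=O)/C(C)=C/C1 | intermediate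
24 | (1(10)E,4Z,6S,7S,8R,9S)-9-acetoxy-6-[(2Z)-2-methylbut-2-enoyloxy]-15-oxogermacra-1(10),4,11(13)-trien-12,8-olide | C1/C(C=O)=C/[C@H](OC(=O)/C(C)=C\C)[C@@H]3C(=C)C(=O)O[C@H]3[C@@H](OC(C)=O)/C(C)=C/C1 | intermediate
25 | (5R,6S,7S,8R,9S,10S)-9-acetoxy-6-[(2Z)-2-methylbut-2-enoyloxy]-15-oxoelema-1,3,11(13)-trien-12,8-olide (CNP0228039.1) | C=C[C@]1(C)[C@H](OC(C)=O)[C@@H]2OC(=O)C(=C)[C@H]2[C@@H](OC(=O)/C(C)=C\C)[C@H]1C(=C)C=O | target

**Step count and risks**

Total step count: 16. Longest linear sequence: 13 steps (steps 1–3 and 7–16).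

Steps most likely to fail:

Step 13 (Mitsunobu inversion). The activated allylic oxyphosphonium group may ionise to the delocalised C4–C6 allyl cation, which would erode inversion or lead to SN2′ attack or elimination, and the phosphine may isomerise the angelate to the tiglate. The fallback sets out from 20. Oxidation with Dess–Martin periodinane would give the 6-ketone F1. A reagent-controlled CBS reduction (catecholborane, with the oxazaborolidine antipode that delivers hydride to the face giving 6S) would give the 6β-alcohol F2. Esterification with 21 through its mixed anhydride with 2,4,6-trichlorobenzoyl chloride (Et3N, toluene, 80 °C, no DMAP) comes back to the route at 22.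

Step 12 (macrocyclisation). Oligomerisation by intermolecular coupling, simple reduction of the allylic bromide, or poor facial selectivity at C6 may intervene. The fallback closes the ring at C5–C6 instead and sets out from 14.
- Acetylation (Ac2O, pyridine) would give the iodo acetate F3.
- DDQ would free the allylic alcohol F4.
- NBS/Me2S would give the bromide F5.
- An indium-mediated Barbier reaction with aqueous formaldehyde (indium powder, THF/H2O) should add C6 at C7 anti to the C8 side chain and give the hydroxymethyl α-methylene lactone F6.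
- Dess–Martin oxidation would give the aldehyde F7.
- A Nozaki–Hiyama–Kishi macrocyclisation of the alkenyl iodide onto this aldehyde (NiCl2 (cat.), CrCl2, DMSO/THF, high dilution) comes back to the route at 20, Felkin-type addition with C8 as the large substituent being expected to give the same 6R carbinol.

Step 7 (vinylogous aldol). The 3-substituent of the silyloxyfuran may lower the anti/syn or the enantiofacial selectivity, and retro-aldol may erode the adduct. The fallback sets out from 7. An anti-selective γ-borylallylboration with (E)-γ-(1,3,2-dioxaborinan-2-yl)allyldiisopinocampheylborane, followed by oxidative work-up (NaOH, H2O2), would give the anti diol F8. Esterification of the less hindered C8 hydroxyl with 2-{[(4-methoxybenzyl)oxy]methyl}prop-2-enoic acid (DCC, DMAP (cat.), CH2Cl2, 0 °C) would give the acrylate F9. Ring-closing metathesis with the second-generation Grubbs catalyst comes back to the route at 14.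

**Further compounds**

F1 | step 13 | (1(10)E,4Z,7R,8R,9S)-9-acetoxy-15-[(tert-butyldiphenylsilyl)oxy]-6-oxogermacra-1(10),4,11(13)-trien-12,8-olide | C1/C(CO[Si](c2ccccc2)(c2ccccc2)C(C)(C)C)=C/C(=O)[C@@H]3C(=C)C(=O)O[C@H]3[C@@H](OC(C)=O)/C(C)=C/C1
F2 | step 13 | (1(10)E,4Z,6S,7S,8R,9S)-9-acetoxy-15-[(tert-butyldiphenylsilyl)oxy]-6-hydroxygermacra-1(10),4,11(13)-trien-12,8-olide | C1/C(CO[Si](c2ccccc2)(c2ccccc2)C(C)(C)C)=C/[C@H](O)[C@@H]3C(=C)C(=O)O[C@H]3[C@@H](OC(C)=O)/C(C)=C/C1
F3 | step 12 | (1S,2E,6Z)-6-{[(tert-butyldiphenylsilyl)oxy]methyl}-7-iodo-1-[(2R)-4-{[(4-methoxybenzyl)oxy]methyl}-5-oxo-2,5-dihydrofuran-2-yl]-2-methylhepta-2,6-dien-1-yl acetate | I/C=C(\CO[Si](c1ccccc1)(c1ccccc1)C(C)(C)C)CC/C=C(\C)[C@H](OC(C)=O)[C@@H]1OC(=O)C(COCc2ccc(OC)cc2)=C1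
F4 | step 12 | (1S,2E,6Z)-6-{[(tert-butyldiphenylsilyl)oxy]methyl}-1-[(2R)-4-(hydroxymethyl)-5-oxo-2,5-dihydrofuran-2-yl]-7-iodo-2-methylhepta-2,6-dien-1-yl acetate | I/C=C(\CO[Si](c1ccccc1)(c1ccccc1)C(C)(C)C)CC/C=C(\C)[C@H](OC(C)=O)[C@@H]1OC(=O)C(CO)=C1
F5 | step 12 | (1S,2E,6Z)-1-[(2R)-4-(bromomethyl)-5-oxo-2,5-dihydrofuran-2-yl]-6-{[(tert-butyldiphenylsilyl)oxy]methyl}-7-iodo-2-methylhepta-2,6-dien-1-yl acetate | I/C=C(\CO[Si](c1ccccc1)(c1ccccc1)C(C)(C)C)CC/C=C(\C)[C@H](OC(C)=O)[C@@H]1OC(=O)C(CBr)=C1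
F6 | step 12 | (1S,2E,6Z)-6-{[(tert-butyldiphenylsilyl)oxy]methyl}-1-[(2R,3S)-3-(hydroxymethyl)-4-methylidene-5-oxooxolan-2-yl]-7-iodo-2-methylhepta-2,6-dien-1-yl acetate | I/C=C(\CO[Si](c1ccccc1)(c1ccccc1)C(C)(C)C)CC/C=C(\C)[C@H](OC(C)=O)[C@@H]1OC(=O)C(=C)[C@H]1CO
F7 | step 12 | (1S,2E,6Z)-6-{[(tert-butyldiphenylsilyl)oxy]methyl}-1-[(2R,3R)-3-formyl-4-methylidene-5-oxooxolan-2-yl]-7-iodo-2-methylhepta-2,6-dien-1-yl acetate | I/C=C(\CO[Si](c1ccccc1)(c1ccccc1)C(C)(C)C)CC/C=C(\C)[C@H](OC(C)=O)[C@@H]1OC(=O)C(=C)[C@H]1C=O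
F8 | step 7 | (3R,4S,5E,9Z)-9-{[(tert-butyldiphenylsilyl)oxy]methyl}-10-iodo-5-methyldeca-1,5,9-triene-3,4-diol | I/C=C(\CO[Si](c1ccccc1)(c1ccccc1)C(C)(C)C)CC/C=C(\C)[C@H](O)[C@H](O)C=C
F9 | step 7 | (3R,4S,5E,9Z)-9-{[(tert-butyldiphenylsilyl)oxy]methyl}-4-hydroxy-10-iodo-5-methyldeca-1,5,9-trien-3-yl 2-{[(4-methoxybenzyl)oxy]methyl}prop-2-enoate | I/C=C(\CO[Si](c1ccccc1)(c1ccccc1)C(C)(C)C)CC/C=C(\C)[C@H](O)[C@H](OC(=O)C(=C)COCc1ccc(OC)cc1)C=C
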